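## Retrosynthetic overview

1. The last two operations are O-demethylation of the methyl tetronate and, before it, a C13–C15 sp2–sp3 Negishi coupling. This coupling joins a (Z)-alkenyl iodide (C1–C14, furan half) to a primary alkylzinc (C15–C25, tetronate half), and the 12Z geometry follows by retention.
2. The key disconnection is C21–C22. β-Lithiated methyl 3-methoxy-2-methylacrylate is an α-lithio enol ether, so it acts as an acyl anion equivalent of the C22 carbonyl. It attacks the aldehyde carbon C21 of α-chloro-(S)-citronellal. The same pot closes the butenolide and loses HCl, which sets 20Z.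
3. C18 (S) is bought with (S)-citronellal, and no later step touches it.
4. The furan half comes from geranyl acetate, which supplies 7E. The sequence is selective ozonolysis, iodo-Wittig olefination to the Z iodide, and copper-catalysed allylic coupling with the 3-furylmethyl Grignard reagent.
5. Ring order: the furan ring is bought (3-furanmethanol). The only ring formed is the tetronate ring, in step 3.

Assumption: locants C1–C25 are the usual ones (furan C1–C4, chain C5–C20 with methyls C9, C14 and C19, tetronate C21–C24 with methyl C25). Commercial (S)-(−)-citronellal is taken as enantiopure.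

## Route

Step 1
Reactants: 1 methyl propanoate; 2 methyl formate
Product: 4 methyl (2E)-3-methoxy-2-methylprop-2-enoate, via sodium formyl enolate 3 (not isolated)
Conditions: NaH, cat. MeOH, THF, 0 °C to rt; then Me2SO4, DMF, rt; distil
Reagents that add atoms: dimethyl sulfate, COS(=O)(=O)OC
Why: Crossed Claisen formylation of the ester, then O-methylation of the hard sodium enolate by the hard electrophile dimethyl sulfate in a dipolar solvent, gives the more stable E β-methoxyacrylate, as in standard β-methoxyacrylate preparations.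

Step 2
Reactants: 5 (S)-(−)-citronellal, (3S)-3,7-dimethyloct-6-enal
Product: 6 (3S)-2-chloro-3,7-dimethyloct-6-enal as a mixture of C2 epimers
Conditions: NCS (1.05 equiv), L-prolinamide (10 mol %), CH2Cl2, 0 °C to rt
Reagents that add atoms: N-chlorosuccinimide, O=C1CCC(=O)N1Cl
Why: Enamine-catalysed α-chlorination of an aldehyde touches only C2, so C3 (the future C18) stays S, the new C–Cl centre is destroyed in step 3, and NCS alone leaves the trisubstituted alkene alone.

Step 3 (key step)
Reactants: 4 methyl (2E)-3-methoxy-2-methylprop-2-enoate; 6 (3S)-2-chloro-3,7-dimethyloct-6-enal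
Product: 10 (5Z)-5-[(2S)-2,6-dimethylhept-5-en-1-ylidene]-4-methoxy-3-methylfuran-2(5H)-one, via vinyllithium 7 (not isolated), via lithium alkoxide adduct 8 (not isolated), via chloro lactone 9 (not isolated)
Conditions: LDA (1.05 equiv), THF, −95 °C, 30 min; add 6, −95 to 0 °C; DBU (0.3 equiv), rt
Reagents that add atoms: none
Why: Proposed new method: ester-chelated β-lithiation of 4 gives an α-lithiated enol ether (acyl anion equivalent of C22) that adds to aldehyde carbon C21, joining two carbonyl-type carbons that are both natively electrophilic; the alkoxide, cis to the ester, lactonises with loss of LiOMe as in the known tetronate synthesis from lithiated β-alkoxyacrylates and aldehydes; the acidic H-5 then allows E1cB loss of chloride (LiOMe as terminal base, DBU as proton shuttle), as in the known base elimination of tetronate aldol mesylates; the Z alkene forms because the E isomer would press the branched chain against the 4-OMe; C18 is not involved.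

Step 4
Reactants: 10 (5Z)-5-[(2S)-2,6-dimethylhept-5-en-1-ylidene]-4-methoxy-3-methylfuran-2(5H)-one
Product: 12 (5Z)-5-[(2S)-5-hydroxy-2-methylpentylidene]-4-methoxy-3-methylfuran-2(5H)-one, via secondary ozonide 11 (not isolated)
Conditions: O3, CH2Cl2, −78 °C (Sudan Red 7B end point); then MeOH, NaBH4, −78 to 0 °C
Reagents that add atoms: ozone, [O-][O+]=O
Why: In this chemoselective ozonolysis with reductive work-up, the isolated electron-rich trisubstituted alkene reacts far faster than the acceptor-conjugated dienyl system of the ylidene tetronate, and borohydride reduces the ozonide and aldehyde much faster than the vinylogous carbonate.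

Step 5
Reactants: 12 (5Z)-5-[(2S)-5-hydroxy-2-methylpentylidene]-4-methoxy-3-methylfuran-2(5H)-one
Product: 13 (5Z)-5-[(2S)-5-iodo-2-methylpentylidene]-4-methoxy-3-methylfuran-2(5H)-one
Conditions: I2, PPh3, imidazole, CH2Cl2, 0 °C to rt
Reagents that add atoms: iodine, II
Why: Appel-type iodination of a primary alcohol under near-neutral conditions leaves the tetronate, the Z alkene and C18 untouched.

Step 6
Reactants: 14 furan-3-ylmethanol
Product: 15 3-(chloromethyl)furan
Conditions: SOCl2, pyridine, Et2O, 0 °C; used directly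
Reagents that add atoms: thionyl chloride, O=S(Cl)Cl
Why: Chlorodehydroxylation through the chlorosulfite, with pyridine buffering the HCl, is the standard preparation of this acid-sensitive furylmethyl chloride.

Step 7
Reactants: 16 geranyl acetate, (2E)-3,7-dimethylocta-2,6-dien-1-yl acetate
Product: 18 (2E)-3-methyl-6-oxohex-2-en-1-yl acetate, via secondary ozonide 17 (not isolated)
Conditions: O3 (1 equiv), CH2Cl2, −78 °C; Me2S, −78 °C to rt
Reagents that add atoms: ozone, [O-][O+]=O
Why: In this site-selective ozonolysis the 6,7-alkene is more electron-rich than the 2,3-alkene, which the allylic acetate deactivates, so the E alkene (the future C7=C8) survives.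

Step 8
Reactants: 19 ethyltriphenylphosphonium iodide; 18 (2E)-3-methyl-6-oxohex-2-en-1-yl acetate
Product: 23 (2E,6Z)-7-iodo-3-methylocta-2,6-dien-1-yl acetate, via ethylidene ylide 20 (not isolated), via iodoethyl phosphonium salt 21 (not isolated), via iodo ylide 22 (not isolated)
Conditions: n-BuLi, THF, 0 °C to rt; I2, −78 °C; NaHMDS, −20 °C; add 18, −78 to −20 °C
Reagents that add atoms: iodine, II
Why: Wittig olefination with the non-stabilised α-iodo ylide (Stork–Zhao-type iodo-olefination) is kinetically controlled and places iodine cis to the chain, giving the (Z)-2-iodoalk-2-ene, and the acetate is inert at these temperatures.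

Step 9
Reactants: 15 3-(chloromethyl)furan; 23 (2E,6Z)-7-iodo-3-methylocta-2,6-dien-1-yl acetate
Product: 25 3-[(3E,7Z)-8-iodo-4-methylnona-3,7-dien-1-yl]furan, via furylmethyl Grignard reagent 24 (not isolated)
Conditions: Mg, THF, rt; then 23, Li2CuCl4 (5 mol %), THF, −30 to 0 °C
Reagents that add atoms: none
Why: Copper-catalysed Grignard allylic substitution occurs at the primary α-carbon because the γ-carbon is fully substituted, retains the E geometry as in dendrolasin-type couplings, and at −30 °C the benzylic-type Grignard reagent neither exchanges nor couples with the alkenyl iodide.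

Step 10
Reactants: 13 (5Z)-5-[(2S)-5-iodo-2-methylpentylidene]-4-methoxy-3-methylfuran-2(5H)-one; 25 3-[(3E,7Z)-8-iodo-4-methylnona-3,7-dien-1-yl]furan
Product: 27 (5Z)-5-[(2S,6Z,10E)-13-(furan-3-yl)-2,6,10-trimethyltrideca-6,10-dien-1-ylidene]-4-methoxy-3-methylfuran-2(5H)-one, via alkylzinc iodide 26 (not isolated)
Conditions: Zn dust, LiCl, THF, 25–40 °C; then 25, PdCl2(dppf) (5 mol %), THF, 40 °C
Reagents that add atoms: none
Why: In this Negishi sp3–sp2 cross-coupling, oxidative addition of the alkenyl iodide to zerovalent palladium and the reductive elimination both proceed with retention, so C15 ends cis to C11 (12Z); the wide-bite-angle dppf suppresses β-hydride elimination; and the mild alkylzinc tolerates lactone, enol ether and furan.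

Step 11
Reactants: 27 (5Z)-5-[(2S,6Z,10E)-13-(furan-3-yl)-2,6,10-trimethyltrideca-6,10-dien-1-ylidene]-4-methoxy-3-methylfuran-2(5H)-one
Product: 29 (5Z)-5-[(2S,6Z,10E)-13-(furan-3-yl)-2,6,10-trimethyltrideca-6,10-dien-1-ylidene]-4-hydroxy-3-methylfuran-2(5H)-one, via sodium tetronate 28 (not isolated)
Conditions: NaSEt, DMF, 50 °C; then cold 1 M HCl to pH 3
Reagents that add atoms: none
Why: SN2 demethylation of the vinylogous methyl carbonate by a soft thiolate is easy because the tetronate anion (conjugate acid pKa about 4) is an excellent leaving group, any thiolate addition to the ylidene is reversible toward the more stable Z form, and neither the alkenes, the furan nor C18 is affected.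

## Compound list

1 | methyl propanoate | CCC(=O)OC | starting material
2 | methyl formate | O=COC | starting material
3 | sodium 3-methoxy-2-methyl-3-oxoprop-1-en-1-olate (enolate of methyl 2-formylpropanoate, in situ) | [Na+].[O-]C=C(C)C(=O)OC | intermediate
4 | methyl (2E)-3-methoxy-2-methylprop-2-enoate | CO/C=C(\C)C(=O)OC | intermediate
5 | (S)-(−)-citronellal, (3S)-3,7-dimethyloct-6-enal | O=CC[C@@H](C)CCC=C(C)C | starting material
6 | (3S)-2-chloro-3,7-dimethyloct-6-enal (C2 epimers) | O=CC(Cl)[C@@H](C)CCC=C(C)C | intermediate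
7 | methyl (2E)-3-lithio-3-methoxy-2-methylprop-2-enoate (Li cis to the ester, in situ) | CO/C([Li])=C(\C)C(=O)OC | intermediate
8 | lithium alkoxide of methyl (2E,6S)-5-chloro-4-hydroxy-3-methoxy-2,6,10-trimethylundeca-2,9-dienoate (in situ) | COC(=O)/C(C)=C(/OC)C([O-])C(Cl)[C@@H](C)CCC=C(C)C.[Li+] | intermediate
9 | 5-[(2S)-1-chloro-2,6-dimethylhept-5-en-1-yl]-4-methoxy-3-methylfuran-2(5H)-one (diastereomers, in situ) | CC1=C(OC)C(C(Cl)[C@@H](C)CCC=C(C)C)OC1=O | intermediate
10 | (5Z)-5-[(2S)-2,6-dimethylhept-5-en-1-ylidene]-4-methoxy-3-methylfuran-2(5H)-one | CC1=C(OC)/C(=C/[C@@H](C)CCC=C(C)C)OC1=O | intermediate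
11 | secondary ozonide (3,3-dimethyl-1,2,4-trioxolan-5-yl compound) of 10 (in situ) | CC1=C(OC)/C(=C/[C@@H](C)CCC2OOC(C)(C)O2)OC1=O | intermediate
12 | (5Z)-5-[(2S)-5-hydroxy-2-methylpentylidene]-4-methoxy-3-methylfuran-2(5H)-one | CC1=C(OC)/C(=C/[C@@H](C)CCCO)OC1=O | intermediate
13 | (5Z)-5-[(2S)-5-iodo-2-methylpentylidene]-4-methoxy-3-methylfuran-2(5H)-one | CC1=C(OC)/C(=C/[C@@H](C)CCCI)OC1=O | intermediate
14 | furan-3-ylmethanol | OCc1ccoc1 | starting material
15 | 3-(chloromethyl)furan | ClCc1ccoc1 | intermediate
16 | geranyl acetate, (2E)-3,7-dimethylocta-2,6-dien-1-yl acetate | CC(=O)OC/C=C(\C)CCC=C(C)C | starting material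
17 | secondary ozonide of the 6,7-alkene of 16 (in situ) | CC(=O)OC/C=C(\C)CCC1OOC(C)(C)O1 | intermediate
18 | (2E)-3-methyl-6-oxohex-2-en-1-yl acetate | CC(=O)OC/C=C(\C)CCC=O | intermediate
19 | ethyltriphenylphosphonium iodide | CC[P+](c1ccccc1)(c1ccccc1)c1ccccc1.[I-] | starting material
20 | ethylidenetriphenylphosphorane (in situ) | CC=P(c1ccccc1)(c1ccccc1)c1ccccc1 | intermediate
21 | (1-iodoethyl)triphenylphosphonium iodide (in situ) | CC(I)[P+](c1ccccc1)(c1ccccc1)c1ccccc1.[I-] | intermediate
22 | (1-iodoethylidene)triphenylphosphorane (in situ) | CC(I)=P(c1ccccc1)(c1ccccc1)c1ccccc1 | intermediate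
23 | (2E,6Z)-7-iodo-3-methylocta-2,6-dien-1-yl acetate | CC(=O)OC/C=C(\C)CC/C=C(/C)I | intermediate
24 | (furan-3-ylmethyl)magnesium chloride (in situ) | Cl[Mg]Cc1ccoc1 | intermediate
25 | 3-[(3E,7Z)-8-iodo-4-methylnona-3,7-dien-1-yl]furan | C/C(I)=C/CC/C(C)=C/CCc1ccoc1 | intermediate
26 | alkylzinc iodide from 13 (in situ) | CC1=C(OC)/C(=C/[C@@H](C)CCC[Zn]I)OC1=O | intermediate
27 | (5Z)-5-[(2S,6Z,10E)-13-(furan-3-yl)-2,6,10-trimethyltrideca-6,10-dien-1-ylidene]-4-methoxy-3-methylfuran-2(5H)-one | CC1=C(OC)/C(=C/[C@@H](C)CCC/C(C)=C\CC/C(C)=C/CCc2ccoc2)OC1=O | intermediate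
28 | sodium salt of 29 (in situ) | CC1=C([O-])/C(=C/[C@@H](C)CCC/C(C)=C\CC/C(C)=C/CCc2ccoc2)OC1=O.[Na+] | intermediate
29 | (5Z)-5-[(2S,6Z,10E)-13-(furan-3-yl)-2,6,10-trimethyltrideca-6,10-dien-1-ylidene]-4-hydroxy-3-methylfuran-2(5H)-one | CC1=C(O)/C(=C/[C@@H](C)CCC/C(C)=C\CC/C(C)=C/CCc2ccoc2)OC1=O | target

## Step count and risks

Total step count: 11.

Longest linear sequence: 6 steps (step 1 or 2, then 3, 4, 5, 10, 11). The furan branch (7, 8, 9, 10, 11) is 5 steps.

The three steps most likely to fail are steps 3, 8 and 9.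

**Step 3.** The risks are enolisation of 6 by 7, epoxide closure of 8 instead of lactonisation, and incomplete Z selectivity. The fallback sets out from 5 and comes back at 10, and step 2 is dropped.
- Vinyllithium 7, made from 4 as before, is added to unchlorinated 5, which is the established aldehyde version of the reaction. Lactonisation gives 5-[(2S)-2,6-dimethylhept-5-en-1-yl]-4-methoxy-3-methylfuran-2(5H)-one F1.
- Deprotonation at C5 with LDA and trapping with PhSeCl at −78 °C gives 5-[(2S)-2,6-dimethylhept-5-en-1-yl]-4-methoxy-3-methyl-5-(phenylselanyl)furan-2(5H)-one F2.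
- H2O2 converts F2 into the selenoxide 5-(benzeneseleninyl)-5-[(2S)-2,6-dimethylhept-5-en-1-yl]-4-methoxy-3-methylfuran-2(5H)-one F3.
- The only β-hydrogens of F3 are on C20, so syn elimination gives 10. The alkene is thus made by a pericyclic elimination and not by E1cB loss of chloride.

**Step 8.** The iodo-Wittig reaction is notoriously moderate in yield and can give de-iodinated or E material. The fallback sets out from 18 and comes back at 27.
- Ramirez dibromo-olefination (CBr4, PPh3) gives (2E)-7,7-dibromo-3-methylhepta-2,6-dien-1-yl acetate F4.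
- A trans-selective Negishi mono-methylation (MeZnBr, PdCl2(DPEphos)) replaces the less hindered bromine. This leaves (2E,6Z)-7-bromo-3-methylocta-2,6-dien-1-yl acetate F5.
- Coupling with 24 as in step 9 gives 3-[(3E,7Z)-8-bromo-4-methylnona-3,7-dien-1-yl]furan F6.
- F6 is joined to 26 with Pd(P(t-Bu)3)2, with retention, to give 27.

**Step 9.** The risks are competing reaction of the Grignard reagent at the alkenyl iodide or the acetate carbonyl, and γ-attack. The fallback sets out from 16 and comes back at 25. The furan is installed before any alkenyl iodide exists, and the aldehyde is masked as an epoxide.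
- mCPBA (1 equiv) gives (2E)-5-(3,3-dimethyloxiran-2-yl)-3-methylpent-2-en-1-yl acetate F7.
- Coupling with 24 under Li2CuCl4 catalysis gives 3-[(3E)-6-(3,3-dimethyloxiran-2-yl)-4-methylhex-3-en-1-yl]furan F8.
- H5IO6 in aqueous THF at 0 °C cleaves the epoxide to (4E)-7-(furan-3-yl)-4-methylhept-4-enal F9.
- Olefination of F9 with iodo ylide 22 gives 25.

## Further compounds

F1 | step 3 | 5-[(2S)-2,6-dimethylhept-5-en-1-yl]-4-methoxy-3-methylfuran-2(5H)-one (C5 epimers) | CC1=C(OC)C(C[C@@H](C)CCC=C(C)C)OC1=O
F2 | step 3 | 5-[(2S)-2,6-dimethylhept-5-en-1-yl]-4-methoxy-3-methyl-5-(phenylselanyl)furan-2(5H)-one | CC1=C(OC)C([Se]c2ccccc2)(C[C@@H](C)CCC=C(C)C)OC1=O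
F3 | step 3 | 5-(benzeneseleninyl)-5-[(2S)-2,6-dimethylhept-5-en-1-yl]-4-methoxy-3-methylfuran-2(5H)-one | CC1=C(OC)C([Se](=O)c2ccccc2)(C[C@@H](C)CCC=C(C)C)OC1=O
F4 | step 8 | (2E)-7,7-dibromo-3-methylhepta-2,6-dien-1-yl acetate | CC(=O)OC/C=C(\C)CCC=C(Br)Br
F5 | step 8 | (2E,6Z)-7-bromo-3-methylocta-2,6-dien-1-yl acetate | CC(=O)OC/C=C(\C)CC/C=C(/C)Br
F6 | step 8 | 3-[(3E,7Z)-8-bromo-4-methylnona-3,7-dien-1-yl]furan | C/C(Br)=C/CC/C(C)=C/CCc1ccoc1
F7 | step 9 | (2E)-5-(3,3-dimethyloxiran-2-yl)-3-methylpent-2-en-1-yl acetate (racemic epoxide) | CC(=O)OC/C=C(\C)CCC1OC1(C)C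
F8 | step 9 | 3-[(3E)-6-(3,3-dimethyloxiran-2-yl)-4-methylhex-3-en-1-yl]furan | CC1(C)OC1CC/C(C)=C/CCc2ccoc2
F9 | step 9 | (4E)-7-(furan-3-yl)-4-methylhept-4-enal | O=CCC/C(C)=C/CCc1ccoc1
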